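## Analysis of the target

Yunnaneic acid C (29) is a bicyclo[2.2.2]oct-5-ene-2,3-dione; its skeleton is numbered here C1 (bridgehead next to the olefinic CH, C6), C2 and C3 (the two carbonyl carbons, C2 on C1), C4 (the other bridgehead), C5 (the olefinic carbon that carries the acrylate), C7 (on C4, carrying CO2H) and C8 (on C1, carrying the 3,4-dihydroxyphenyl ring). The (E)-acrylate on C5 is esterified with the secondary hydroxyl of (R)-3-(3,4-dihydroxyphenyl)lactic acid, so there are five stereocentres: C1, C4, C7 and C8 in the bicycle and the lactate carbon outside it. The two bridgeheads are tied to each other, the aryl group on C8 stands over the C5=C6 bridge and the carboxyl on C7 over the C2–C3 bridge, so these two groups are trans; the lactate centre is remote and must be brought in enantiopure. The sensitive groups are the strained, non-enolisable 1,2-diketone (hydration, nucleophiles, base-induced ring contraction), two air-sensitive catechols, an acrylate ester of an α-acyloxy acid that forbids any late saponification, and an electrophilic dienoate. The difficulty is to build the bridged ring with four contiguous stereocentres as one enantiomer, with the aryl group on the olefin side, and to finish with mild acid only. The strategy rests on one feature: C5 is sp2 and bonded to bridgehead C4, and C4 is β to the C7 carboxyl carbon and α to the C3 ketone. The C4–C5 bond can therefore be made last, by adding a C5 vinyl radical, held on C1 through C6, to C4 of a cyclohexenone whose C4=C7 double bond carries the ester on C7 and is conjugated with the C3 carbonyl.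

## Retrosynthetic reasoning

29 to 28. Only protecting groups are removed: two catechol acetonides and two tert-butyl esters. All four are chosen to fall in one acidolysis, because base would cleave the acrylate ester and attack the diketone.

28 to 27. The C2 carbonyl is taken out. C2 is the only enolisable position next to the C3 ketone (C4 is a bridgehead), so a Riley-type α-oxidation can only go there and cannot over-oxidise to an enone. It is placed after the olefination so that the electrophilic diketone never meets an ylide or fluoride.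

27 to 21 and 26. The acrylate C=C is cut by a Wittig disconnection. This is the convergent step: the aldehyde 21 carries the whole bicycle, and the stabilised ylide 26 brings the lactate stereocentre and should give the (E)-alkene.

26 back to 22. The ylide comes from the protected hydroxy ester 25, which comes from (R)-danshensu 22 through the bis-acetonide 23 and the hydroxy acid 24. No bond at the stereocentre is touched.

21 to 19. The formyl group is traced back through the allylic alcohol 20 to the silyl ether of 19. This oxidation level is robust in the ring-forming step.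

19 to 17 (key disconnection). The C4–C5 bond is cut. This opens the bicycle to the monocyclic keto-enoate 17, in which C1 carries a (Z)-2-iodoallyl-type arm cis to the aryl group on C8. Cutting here and not at a bridge carbon–carbon single bond gains the most. The forward closure makes the ring, puts the C5=C6 olefin with its carbon substituent in its final place, and keeps C3 as a ketone. It creates C4 by the geometry of the tether and leaves C7 as an ester α-carbon that can be equilibrated (through 18) to the trans arrangement.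

17 to 11. The C3 carbonyl is removed. An oxygen on C3 cannot be carried through the cycloaddition, since a donor at that diene terminus would reverse its regiochemistry. Direct allylic C–H oxidation would have to tell C3–H from the benzylic C8–H and the other allylic positions. The γ-position of the enoate is therefore oxidised through its dienolate: α-selenenylation at C7 and [2,3]-shift of the selenoxide move oxygen to C3 (11 through 12–15 to 16), and the alcohol 16 is oxidised to 17.

11 to 8. The side arm is taken back to a formyl group on C1: silyl ether 11 from alcohol 10, this from the (Z)-α-iodoacrylate 9, and 9 from aldehyde 8 by iodo-olefination. The hydride reduction is placed before C3 becomes a ketone.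

8 to 6 and 7. The cyclohexene is cut at C1–C8 and C2–C3, a Diels–Alder disconnection to the aryl diene 6 and acrolein 7. The endo transition state makes the formyl and aryl groups cis, and a chiral secondary amine sets the absolute configuration. The C7 ester is already on the diene.

6 to 1. The diene must have the aryl group trans to the vinyl group to reach the s-cis form. It is therefore built from the gem-dibromoalkene 3: the bromine trans to the aryl ring is replaced first (4), and the remaining bromine is then exchanged for the ester through the alkenyllithium 5. Compound 3 comes from aldehyde 2, the acetonide of 1.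

## Alternatives that were turned down

Alternative 1: The dione bridge is cut at C1–C2 and C3–C4, so that C2 and C3 come from a vinyl group tied to the C7 carboxyl as an enol ester. In the forward step, heating the vinyl ester A1 would let its O-vinyl group add across the ring diene (C4=C5–C6=C1) to give the tricyclic lactone aldehyde A2.
- For it: two C–C bonds and the bicycle form in one thermal step. The lactone fixes the C7 carboxyl on the C2–C3 side without equilibration, C3 is already oxygenated, and the C5 formyl group is ready for olefination.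
- Against it: an enol ester is an unactivated dienophile. It reaches the diene only from the disfavoured s-cis rotamer of the ester, through a strained transition state in which a five-membered lactone spans two ring atoms.
- Against it: A1 is a 5,6-dihydrobenzoate. At the temperatures needed it should aromatise or undergo 1,5-hydrogen shifts, and no catalytic asymmetric entry to it is apparent.
- Against it: after the cycloaddition the lactone must be opened and both C3 and C2 oxidised beside a free C7 acid.
- Comparison: it is stronger in bond economy and in the control of C7. The chosen route offers instead a precursor (17) that is stable under neutral conditions, enantiocontrol from one catalytic cycloaddition, and C3 already a ketone.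

Alternative 2: The C4–C7 bond is cut, with the C7 carboxyl tied as a lactone to an allylic oxygen on C2. In the forward step, enolisation and O-silylation of the cis-fused lactone A3 and warming would bring about an Ireland–Claisen ring contraction to the acid A4 (C4–C7 formed, C2–O broken, C2=C3 as the new olefin).
- For it: the step is sigmatropic and stereospecific, sets C4 and C7 together, and frees the acid.
- For it: the C2=C3 olefin is an ideal latent dione (dihydroxylation, double oxidation). On this point it is stronger than the chosen route, which needs a selenium oxidation.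
- Against it: the allyl unit lies in the carbocycle and the ketene acetal in the fused lactone, so only a strained, boat-like bridged transition state is available.
- Against it: in A4, C5 is a masked ketone and C6 a methylene, so the C5=C6 olefin and the whole acrylate arm still have to be built. A3 itself needs three stereocentres (C1, C2, C8) before the key step.
- Comparison: the chosen route installs C5=C6 with its carbon substituent in the key step and needs only two stereocentres beforehand.

Alternative 3: The C5=C6 bond is cut. In the forward step, ring-closing enyne metathesis with a ruthenium alkylidene would join the vinyl group on C1 and the ethynyl group on C4 of the cyclohexane A5 to give the diene A6.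
- For it: it is catalytic, neutral and free of tin. It forms the olefin bridge, leaves a vinyl group on C5 that could be extended to the acrylate, and carries C2 as a ketal.
- Against it: the key step creates no stereocentre. All four (C1, C4, C7, C8) must be present in A5, including a cis-1,4 pair that must both be axial to meet.
- Against it: bridging a chair cyclohexane by metathesis is strained and competes with intermolecular metathesis. C3 is still a methylene, and the 1,3-diene of A6 is a poor partner for selective further metathesis.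
- Comparison: it is equal to the chosen route in needing a late α-oxidation and stronger in avoiding tin. The radical closure offers instead stereochemical economy: C4 and C7 are fixed in or right after the key step, and the rest comes from one catalytic cycloaddition.

Key step: step 11

Abbreviations: Ar = 2,2-dimethyl-1,3-benzodioxol-5-yl (catechol acetonide); TBS = tert-butyl(dimethyl)silyl. Remark: (R)-danshensu (22) is used as the free acid; its commercial sodium salt would be acidified first.

## Route

Step 1
Reactants: 1 3,4-dihydroxybenzaldehyde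
Product: 2 2,2-dimethyl-1,3-benzodioxole-5-carbaldehyde
Conditions: Me2C(OMe)2, TsOH·H2O (cat.), PhH, reflux, 4 Å MS
Reagents that add atoms: 2,2-dimethoxypropane, COC(C)(C)OC
Why: Acid-catalysed transketalisation of the catechol, driven by removal of methanol; the acetonide survives bases, organolithiums, hydrides and oxidants and falls only to aqueous trifluoroacetic acid at the end.

Step 2
Reactants: 2 2,2-dimethyl-1,3-benzodioxole-5-carbaldehyde
Product: 3 5-(2,2-dibromoethenyl)-2,2-dimethyl-1,3-benzodioxole
Conditions: CBr4, PPh3, CH2Cl2, 0 °C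
Reagents that add atoms: tetrabromomethane, BrC(Br)(Br)Br
Why: Dibromo-olefination of the Corey–Fuchs type (Wittig reaction of Ph3P=CBr2 made in the flask), reliable for electron-rich aromatic aldehydes.

Step 3
Reactants: 3 5-(2,2-dibromoethenyl)-2,2-dimethyl-1,3-benzodioxole
Product: 4 5-[(1Z)-2-bromobuta-1,3-dien-1-yl]-2,2-dimethyl-1,3-benzodioxole
Conditions: Bu3SnCH=CH2, Pd2(dba)3 (2.5 mol%), tri(2-furyl)phosphine, PhMe, 100 °C
Reagents that add atoms: tributyl(vinyl)stannane, C=C[Sn](CCCC)(CCCC)CCCC
Why: Stille mono-coupling of a 1,1-dibromoalkene; zerovalent palladium inserts first into the less hindered C–Br bond trans to the aryl ring, so the vinyl group ends trans to the aryl group and the remaining bromine cis to it.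

Step 4
Reactants: 4 5-[(1Z)-2-bromobuta-1,3-dien-1-yl]-2,2-dimethyl-1,3-benzodioxole
Product: 6 tert-butyl (2Z)-2-(Ar-methylidene)but-3-enoate, via dienyllithium 5 (not isolated)
Conditions: t-BuLi (2.1 equiv), THF, −78 °C; then Boc2O, −78 → 0 °C
Reagents that add atoms: di-tert-butyl dicarbonate, CC(C)(C)OC(=O)OC(=O)OC(C)(C)C
Why: Bromine–lithium exchange proceeds with retention of alkene geometry and is much faster than carbolithiation at −78 °C; acylation of 5 by Boc2O gives the tert-butyl ester with the aryl group cis to the ester and trans to the vinyl group, the geometry a Diels–Alder diene needs.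

Step 5
Reactants: 6 tert-butyl (2Z)-2-(Ar-methylidene)but-3-enoate; 7 acrolein
Product: 8 tert-butyl (5S,6R)-6-Ar-5-formylcyclohex-1-ene-1-carboxylate
Conditions: 7 (3 equiv), (5R)-5-benzyl-2,2,3-trimethylimidazolidin-4-one hydrochloride (20 mol%), MeCN–H2O 95:5, 0 °C → rt
Reagents that add atoms: none
Why: Iminium-ion catalysed Diels–Alder reaction; in this polar, asynchronous addition the CH2 terminus of the diene bonds first to the β-carbon of the iminium ion (the charge is then carried by the aryl-substituted allyl unit and not by the ester-bearing carbon), which puts the formyl carbon next to C8. The endo transition state sets formyl and aryl cis, and the benzyl group of the (5R) catalyst covers one face of the E-iminium ion so that the diene adds to the other, giving the (5S,6R) adduct.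

Step 6
Reactants: 8 tert-butyl (5S,6R)-6-Ar-5-formylcyclohex-1-ene-1-carboxylate
Product: 9 tert-butyl (5S,6R)-6-Ar-5-[(1Z)-3-ethoxy-2-iodo-3-oxoprop-1-en-1-yl]cyclohex-1-ene-1-carboxylate
Conditions: Ph3P=CHCO2Et, N-iodosuccinimide, CH2Cl2, −20 °C; then 8, −20 °C → rt
Reagents that add atoms: ethyl (triphenylphosphoranylidene)acetate, CCOC(=O)C=P(c1ccccc1)(c1ccccc1)c1ccccc1; N-iodosuccinimide, O=C1CCC(=O)N1I
Why: Wittig olefination with the α-iodo ylide formed in the flask; the stabilised ylide places the ester trans to the ring carbon, giving the (Z)-α-iodoacrylate, and is too weakly basic to epimerise the formyl-bearing carbon.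

Step 7
Reactants: 9 tert-butyl (5S,6R)-6-Ar-5-[(1Z)-3-ethoxy-2-iodo-3-oxoprop-1-en-1-yl]cyclohex-1-ene-1-carboxylate
Product: 10 tert-butyl (5S,6R)-6-Ar-5-[(1Z)-3-hydroxy-2-iodoprop-1-en-1-yl]cyclohex-1-ene-1-carboxylate
Conditions: i-Bu2AlH (2.3 equiv), CH2Cl2, −78 °C; aq. potassium sodium tartrate
Reagents that add atoms: none
Why: 1,2-Reduction of the unhindered, iodine-activated ethyl ester to the allylic alcohol; the hindered, α-branched tert-butyl enoate is far slower at −78 °C, and the vinyl iodide is inert to the hydride.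

Step 8
Reactants: 10 tert-butyl (5S,6R)-6-Ar-5-[(1Z)-3-hydroxy-2-iodoprop-1-en-1-yl]cyclohex-1-ene-1-carboxylate
Product: 11 tert-butyl (5S,6R)-6-Ar-5-[(1Z)-3-(TBS-oxy)-2-iodoprop-1-en-1-yl]cyclohex-1-ene-1-carboxylate
Conditions: TBSCl, imidazole, DMF, rt
Reagents that add atoms: tert-butyl(chloro)dimethylsilane, CC(C)(C)[Si](C)(C)Cl
Why: Standard silylation of a primary allylic alcohol; the ether withstands amide bases, peroxide, the periodinane and tin hydride.

Step 9
Reactants: 11 tert-butyl (5S,6R)-6-Ar-5-[(1Z)-3-(TBS-oxy)-2-iodoprop-1-en-1-yl]cyclohex-1-ene-1-carboxylate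
Product: 16 tert-butyl (3RS,5S,6R)-6-Ar-3-hydroxy-5-[(1Z)-3-(TBS-oxy)-2-iodoprop-1-en-1-yl]cyclohex-1-ene-1-carboxylate, via lithium dienolate 12 (not isolated), via α-selenide 13 (not isolated), via selenoxide 14 (not isolated), via allyl selenenate 15 (not isolated)
Conditions: LiN(i-Pr)2 (1.2 equiv), THF–DMPU, −78 °C; PhSeCl, −78 °C; then 30% H2O2, pyridine, CH2Cl2, 0 °C
Reagents that add atoms: hydrogen peroxide, OO
Why: γ-Deprotonation of the enoate (C3–H is the only acidic hydrogen; C8–H gives no conjugated anion) and α-selenenylation of the dienolate, then selenoxide [2,3]-sigmatropic shift and cleavage of the selenenate, a known γ-hydroxylation of α,β-unsaturated esters that returns the double bond to C4=C7. The new C3 centre is a mixture, which does not matter, and the trisubstituted vinyl iodide tolerates the amide base at −78 °C.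

Step 10
Reactants: 16 tert-butyl (3RS,5S,6R)-6-Ar-3-hydroxy-5-[(1Z)-3-(TBS-oxy)-2-iodoprop-1-en-1-yl]cyclohex-1-ene-1-carboxylate
Product: 17 tert-butyl (5S,6R)-6-Ar-5-[(1Z)-3-(TBS-oxy)-2-iodoprop-1-en-1-yl]-3-oxocyclohex-1-ene-1-carboxylate
Conditions: 1,1,1-triacetoxy-1λ5,2-benziodoxol-3(1H)-one, CH2Cl2, 0 °C → rt
Reagents that add atoms: none
Why: Periodinane oxidation of the secondary allylic alcohol under non-basic conditions, so that the γ-acidic C8–H of the keto-enoate is not epimerised and the double bond does not migrate.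

Step 11
Reactants: 17 tert-butyl (5S,6R)-6-Ar-5-[(1Z)-3-(TBS-oxy)-2-iodoprop-1-en-1-yl]-3-oxocyclohex-1-ene-1-carboxylate
Product: 19 tert-butyl (1R,2R,3S,4R)-3-Ar-6-(TBS-oxymethyl)-7-oxobicyclo[2.2.2]oct-5-ene-2-carboxylate, via C7 epimer 18 (not isolated)
Conditions: Bu3SnH (1.3 equiv) and azobisisobutyronitrile (0.2 equiv) added over 6 h, PhH, 80 °C, 5 mM; MeCN–hexane partition; then t-BuOK (0.3 equiv), t-BuOH–THF, rt
Reagents that add atoms: none
Why: Bu3Sn• removes iodine from C5; the σ-vinyl radical inverts faster than it reacts, so the (Z) geometry of 17 is irrelevant, and with the C1 arm axial it adds to C4 of the C4=C7 bond, the closest known reaction type being the cyclisation of halovinyl side chains onto cyclohexenones and cyclohexenoates to bicyclo[2.2.2]octenes. The ring C5–C6–C1–C2–C3–C4 closes in the 6-exo-trig mode (the same bond counts as 6-endo through C1–C8–C7), and this closes the bicycle. C4 needs no outside control: the two-atom tether on C1 reaches only the ring face on which it stands, and because arm and aryl are cis in 17 the aryl group ends over the new C5=C6 bridge. The step needs attack at C4 and not at C7 (a 5-exo closure to a bicyclo[3.2.1]octene); C4 is the unsubstituted terminus and β to the ester, so attack there gives a tertiary ester-stabilised radical, whereas C7 is fully substituted and flanked by the aryl-bearing C8 and the tert-butyl ester, and at low stannane concentration any C7 adduct (an α-keto radical at C4) can pass through the cyclopropylcarbinyl radical to the same C7 radical. Slow addition at high dilution also keeps hydrogen transfer to the vinyl radical slower than ring closure, and iodine abstraction is much faster than stannyl addition to the enone. The C7 radical should take hydrogen mainly on its open face, the one turned to the C3 carbonyl, giving 18 with the ester cis to the aryl group. C7 is therefore set under thermodynamic control: catalytic t-BuOK (an amine base would be too weak for an unactivated tert-butyl ester) epimerises the only acidic stereocentre to the trans isomer 19, in which the ester no longer eclipses the aryl group; the bridgeheads and the non-acidic C8 cannot change.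

Step 12
Reactants: 19 tert-butyl (1R,2R,3S,4R)-3-Ar-6-(TBS-oxymethyl)-7-oxobicyclo[2.2.2]oct-5-ene-2-carboxylate
Product: 20 tert-butyl (1R,2R,3S,4R)-3-Ar-6-(hydroxymethyl)-7-oxobicyclo[2.2.2]oct-5-ene-2-carboxylate
Conditions: HF·pyridine, pyridine, THF, 0 °C → rt
Reagents that add atoms: none
Why: Buffered fluoride desilylation of the primary silyl ether; acetonide, tert-butyl ester and ketone are untouched and no base is present to disturb C7.

Step 13
Reactants: 20 tert-butyl (1R,2R,3S,4R)-3-Ar-6-(hydroxymethyl)-7-oxobicyclo[2.2.2]oct-5-ene-2-carboxylate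
Product: 21 tert-butyl (1R,2R,3S,4R)-3-Ar-6-formyl-7-oxobicyclo[2.2.2]oct-5-ene-2-carboxylate
Conditions: MnO2 (activated), CH2Cl2, rt
Reagents that add atoms: none
Why: Selective oxidation of the allylic alcohol to the enal on a neutral heterogeneous oxidant; no over-oxidation and no epimerisable centre is exposed.

Step 14
Reactants: 22 (R)-danshensu [(2R)-3-(3,4-dihydroxyphenyl)-2-hydroxypropanoic acid]
Product: 23 (5R)-5-(Ar-methyl)-2,2-dimethyl-1,3-dioxolan-4-one
Conditions: Me2C(OMe)2, TsOH·H2O (cat.), PhH, reflux, 4 Å MS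
Reagents that add atoms: 2,2-dimethoxypropane, COC(C)(C)OC
Why: The same acid-catalysed ketalisation closes both the catechol acetonide and the dioxolanone of the α-hydroxy acid; no bond at the stereocentre is broken and acid does not racemise it.

Step 15
Reactants: 23 (5R)-5-(Ar-methyl)-2,2-dimethyl-1,3-dioxolan-4-one
Product: 24 (2R)-3-Ar-2-hydroxypropanoic acid
Conditions: LiOH, THF–H2O, 0 °C; then 1 M HCl to pH 3, 0 °C
Reagents that add atoms: lithium hydroxide, [Li+].[OH-]
Why: The activated dioxolanone is saponified quickly at 0 °C and its hemiketal collapses with loss of acetone, while the aryl acetonide is stable to base and to the brief cold acidification.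

Step 16
Reactants: 24 (2R)-3-Ar-2-hydroxypropanoic acid
Product: 25 tert-butyl (2R)-3-Ar-2-hydroxypropanoate
Conditions: t-BuOC(=NH)CCl3, cyclohexane–CH2Cl2, rt
Reagents that add atoms: tert-butyl 2,2,2-trichloroacetimidate, CC(C)(C)OC(=N)C(Cl)(Cl)Cl
Why: Carboxylic acids are tert-butylated by the imidate without added acid, whereas the secondary alcohol needs a Lewis acid, so only the acid reacts and the acetonide is not exposed to strong acid.

Step 17
Reactants: 25 tert-butyl (2R)-3-Ar-2-hydroxypropanoate
Product: 26 tert-butyl (2R)-3-Ar-2-{[(triphenylphosphoranylidene)acetyl]oxy}propanoate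
Conditions: Ph3P=C=C=O, PhMe, 90 °C
Reagents that add atoms: (triphenylphosphoranylidene)ketene, O=C=C=P(c1ccccc1)(c1ccccc1)c1ccccc1
Why: Addition of the alcohol O–H across the cumulated ylide gives the ester-stabilised phosphorane directly and under neutral conditions, so the α-acyloxy ester centre is not at risk.

Step 18
Reactants: 21 tert-butyl (1R,2R,3S,4R)-3-Ar-6-formyl-7-oxobicyclo[2.2.2]oct-5-ene-2-carboxylate; 26 tert-butyl (2R)-3-Ar-2-{[(triphenylphosphoranylidene)acetyl]oxy}propanoate
Product: 27 tert-butyl (1R,2R,3S,4R)-3-Ar-6-[(1E)-3-{[(2R)-3-Ar-1-tert-butoxy-1-oxopropan-2-yl]oxy}-3-oxoprop-1-en-1-yl]-7-oxobicyclo[2.2.2]oct-5-ene-2-carboxylate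
Conditions: PhMe, 80 °C
Reagents that add atoms: none
Why: Wittig olefination with a stabilised ylide gives the (E)-acrylate; the ylide reacts with the aldehyde and not with the unactivated C3 ketone, which is why this step precedes formation of the diketone.

Step 19
Reactants: 27 tert-butyl (1R,2R,3S,4R)-3-Ar-6-[(1E)-3-{[(2R)-3-Ar-1-tert-butoxy-1-oxopropan-2-yl]oxy}-3-oxoprop-1-en-1-yl]-7-oxobicyclo[2.2.2]oct-5-ene-2-carboxylate
Product: 28 tert-butyl (1R,2R,3S,4R)-3-Ar-6-[(1E)-3-{[(2R)-3-Ar-1-tert-butoxy-1-oxopropan-2-yl]oxy}-3-oxoprop-1-en-1-yl]-7,8-dioxobicyclo[2.2.2]oct-5-ene-2-carboxylate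
Conditions: SeO2 (1.5 equiv), 1,4-dioxane (wet), 90 °C
Reagents that add atoms: selenium dioxide, O=[Se]=O
Why: Riley oxidation of the ketone α-methylene; C2 is the only position that can enolise (C4 is a bridgehead) and no enone can form, the same situation as in the oxidation of camphor to camphorquinone. The dienoate has no allylic hydrogen outside the bridgeheads, and esters and acetonides tolerate the weakly acidic medium.

Step 20
Reactants: 28 tert-butyl (1R,2R,3S,4R)-3-Ar-6-[(1E)-3-{[(2R)-3-Ar-1-tert-butoxy-1-oxopropan-2-yl]oxy}-3-oxoprop-1-en-1-yl]-7,8-dioxobicyclo[2.2.2]oct-5-ene-2-carboxylate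
Product: 29 yunnaneic acid C
Conditions: CF3CO2H–H2O 9:1, 0 °C → rt
Reagents that add atoms: none
Why: One acidolysis cleaves both tert-butyl esters and hydrolyses both catechol acetonides; the acrylate ester, the non-enolisable diketone and all stereocentres are stable to aqueous acid.

## Compound list

1 | 3,4-dihydroxybenzaldehyde | O=Cc1ccc(O)c(O)c1 | starting material
2 | 2,2-dimethyl-1,3-benzodioxole-5-carbaldehyde | O=Cc1ccc2OC(C)(C)Oc2c1 | intermediate
3 | 5-(2,2-dibromoethenyl)-2,2-dimethyl-1,3-benzodioxole | BrC(Br)=Cc1ccc2OC(C)(C)Oc2c1 | intermediate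
4 | 5-[(1Z)-2-bromobuta-1,3-dien-1-yl]-2,2-dimethyl-1,3-benzodioxole | C=C/C(Br)=C/c1ccc2OC(C)(C)Oc2c1 | intermediate
5 | [(1E)-1-(2,2-dimethyl-1,3-benzodioxol-5-yl)buta-1,3-dien-2-yl]lithium (not isolated) | C=C/C([Li])=C/c1ccc2OC(C)(C)Oc2c1 | intermediate
6 | tert-butyl (2Z)-2-[(2,2-dimethyl-1,3-benzodioxol-5-yl)methylidene]but-3-enoate | C=C/C(C(=O)OC(C)(C)C)=C/c1ccc2OC(C)(C)Oc2c1 | intermediate
7 | acrolein (prop-2-enal) | C=CC=O | starting material
8 | tert-butyl (5S,6R)-6-(2,2-dimethyl-1,3-benzodioxol-5-yl)-5-formylcyclohex-1-ene-1-carboxylate (formyl and aryl cis) | O=C[C@H]1CCC=C(C(=O)OC(C)(C)C)[C@H]1c1ccc2OC(C)(C)Oc2c1 | intermediate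
9 | tert-butyl (5S,6R)-6-(2,2-dimethyl-1,3-benzodioxol-5-yl)-5-[(1Z)-3-ethoxy-2-iodo-3-oxoprop-1-en-1-yl]cyclohex-1-ene-1-carboxylate | CCOC(=O)/C(I)=C/[C@H]1CCC=C(C(=O)OC(C)(C)C)[C@H]1c1ccc2OC(C)(C)Oc2c1 | intermediate
10 | tert-butyl (5S,6R)-6-(2,2-dimethyl-1,3-benzodioxol-5-yl)-5-[(1Z)-3-hydroxy-2-iodoprop-1-en-1-yl]cyclohex-1-ene-1-carboxylate | OC/C(I)=C/[C@H]1CCC=C(C(=O)OC(C)(C)C)[C@H]1c1ccc2OC(C)(C)Oc2c1 | intermediate
11 | tert-butyl (5S,6R)-5-[(1Z)-3-{[tert-butyl(dimethyl)silyl]oxy}-2-iodoprop-1-en-1-yl]-6-(2,2-dimethyl-1,3-benzodioxol-5-yl)cyclohex-1-ene-1-carboxylate | CC(C)(C)[Si](C)(C)OC/C(I)=C/[C@H]1CCC=C(C(=O)OC(C)(C)C)[C@H]1c1ccc2OC(C)(C)Oc2c1 | intermediate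
12 | lithium dienolate of 11 (lithium tert-butoxy[(5S,6R)-5-(iodoalkenyl)-6-arylcyclohex-2-en-1-ylidene]methanolate; not isolated) | CC(C)(C)[Si](C)(C)OC/C(I)=C/[C@H]1CC=CC(=C(O[Li])OC(C)(C)C)[C@H]1c1ccc2OC(C)(C)Oc2c1 | intermediate
13 | tert-butyl (1RS,5S,6R)-5-[(1Z)-3-{[tert-butyl(dimethyl)silyl]oxy}-2-iodoprop-1-en-1-yl]-6-(2,2-dimethyl-1,3-benzodioxol-5-yl)-1-(phenylselanyl)cyclohex-2-ene-1-carboxylate (not isolated) | CC(C)(C)[Si](C)(C)OC/C(I)=C/[C@H]1CC=CC([Se]c2ccccc2)(C(=O)OC(C)(C)C)[C@H]1c1ccc2OC(C)(C)Oc2c1 | intermediate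
14 | Se-oxide of 13 (1-benzeneseleninyl compound; not isolated) | CC(C)(C)[Si](C)(C)OC/C(I)=C/[C@H]1CC=CC([Se](=O)c2ccccc2)(C(=O)OC(C)(C)C)[C@H]1c1ccc2OC(C)(C)Oc2c1 | intermediate
15 | tert-butyl (3RS,5S,6R)-5-[(1Z)-3-{[tert-butyl(dimethyl)silyl]oxy}-2-iodoprop-1-en-1-yl]-6-(2,2-dimethyl-1,3-benzodioxol-5-yl)-3-[(phenylselanyl)oxy]cyclohex-1-ene-1-carboxylate (not isolated) | CC(C)(C)[Si](C)(C)OC/C(I)=C/[C@H]1CC(O[Se]c2ccccc2)C=C(C(=O)OC(C)(C)C)[C@H]1c1ccc2OC(C)(C)Oc2c1 | intermediate
16 | tert-butyl (3RS,5S,6R)-5-[(1Z)-3-{[tert-butyl(dimethyl)silyl]oxy}-2-iodoprop-1-en-1-yl]-6-(2,2-dimethyl-1,3-benzodioxol-5-yl)-3-hydroxycyclohex-1-ene-1-carboxylate | CC(C)(C)[Si](C)(C)OC/C(I)=C/[C@H]1CC(O)C=C(C(=O)OC(C)(C)C)[C@H]1c1ccc2OC(C)(C)Oc2c1 | intermediate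
17 | tert-butyl (5S,6R)-5-[(1Z)-3-{[tert-butyl(dimethyl)silyl]oxy}-2-iodoprop-1-en-1-yl]-6-(2,2-dimethyl-1,3-benzodioxol-5-yl)-3-oxocyclohex-1-ene-1-carboxylate (arm and aryl cis; key-step precursor) | CC(C)(C)[Si](C)(C)OC/C(I)=C/[C@H]1CC(=O)C=C(C(=O)OC(C)(C)C)[C@H]1c1ccc2OC(C)(C)Oc2c1 | intermediate
18 | tert-butyl (1R,2S,3S,4R)-6-({[tert-butyl(dimethyl)silyl]oxy}methyl)-3-(2,2-dimethyl-1,3-benzodioxol-5-yl)-7-oxobicyclo[2.2.2]oct-5-ene-2-carboxylate (ester cis to aryl; not isolated) | CC(C)(C)[Si](C)(C)OCC1=C[C@H]2CC(=O)[C@@H]1[C@@H](C(=O)OC(C)(C)C)[C@H]2c1ccc2OC(C)(C)Oc2c1 | intermediate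
19 | tert-butyl (1R,2R,3S,4R)-6-({[tert-butyl(dimethyl)silyl]oxy}methyl)-3-(2,2-dimethyl-1,3-benzodioxol-5-yl)-7-oxobicyclo[2.2.2]oct-5-ene-2-carboxylate (ester trans to aryl, aryl over the olefin bridge; key-step product) | CC(C)(C)[Si](C)(C)OCC1=C[C@H]2CC(=O)[C@@H]1[C@H](C(=O)OC(C)(C)C)[C@H]2c1ccc2OC(C)(C)Oc2c1 | intermediate
20 | tert-butyl (1R,2R,3S,4R)-3-(2,2-dimethyl-1,3-benzodioxol-5-yl)-6-(hydroxymethyl)-7-oxobicyclo[2.2.2]oct-5-ene-2-carboxylate | OCC1=C[C@H]2CC(=O)[C@@H]1[C@H](C(=O)OC(C)(C)C)[C@H]2c1ccc2OC(C)(C)Oc2c1 | intermediate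
21 | tert-butyl (1R,2R,3S,4R)-3-(2,2-dimethyl-1,3-benzodioxol-5-yl)-6-formyl-7-oxobicyclo[2.2.2]oct-5-ene-2-carboxylate | O=CC1=C[C@H]2CC(=O)[C@@H]1[C@H](C(=O)OC(C)(C)C)[C@H]2c1ccc2OC(C)(C)Oc2c1 | intermediate
22 | (R)-danshensu, (2R)-3-(3,4-dihydroxyphenyl)-2-hydroxypropanoic acid | O[C@H](Cc1ccc(O)c(O)c1)C(=O)O | starting material
23 | (5R)-5-[(2,2-dimethyl-1,3-benzodioxol-5-yl)methyl]-2,2-dimethyl-1,3-dioxolan-4-one | CC1(C)O[C@H](Cc2ccc3OC(C)(C)Oc3c2)C(=O)O1 | intermediate
24 | (2R)-3-(2,2-dimethyl-1,3-benzodioxol-5-yl)-2-hydroxypropanoic acid | O[C@H](Cc1ccc2OC(C)(C)Oc2c1)C(=O)O | intermediate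
25 | tert-butyl (2R)-3-(2,2-dimethyl-1,3-benzodioxol-5-yl)-2-hydroxypropanoate | O[C@H](Cc1ccc2OC(C)(C)Oc2c1)C(=O)OC(C)(C)C | intermediate
26 | tert-butyl (2R)-3-(2,2-dimethyl-1,3-benzodioxol-5-yl)-2-{[(triphenyl-λ5-phosphanylidene)acetyl]oxy}propanoate | O=C(C=P(c1ccccc1)(c1ccccc1)c1ccccc1)O[C@H](Cc1ccc2OC(C)(C)Oc2c1)C(=O)OC(C)(C)C | intermediate
27 | tert-butyl (1R,2R,3S,4R)-6-[(1E)-3-{[(2R)-1-tert-butoxy-3-(2,2-dimethyl-1,3-benzodioxol-5-yl)-1-oxopropan-2-yl]oxy}-3-oxoprop-1-en-1-yl]-3-(2,2-dimethyl-1,3-benzodioxol-5-yl)-7-oxobicyclo[2.2.2]oct-5-ene-2-carboxylate | O=C(/C=C/C1=C[C@H]2CC(=O)[C@@H]1[C@H](C(=O)OC(C)(C)C)[C@H]2c1ccc2OC(C)(C)Oc2c1)O[C@H](Cc1ccc2OC(C)(C)Oc2c1)C(=O)OC(C)(C)C | intermediate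
28 | tert-butyl (1R,2R,3S,4R)-6-[(1E)-3-{[(2R)-1-tert-butoxy-3-(2,2-dimethyl-1,3-benzodioxol-5-yl)-1-oxopropan-2-yl]oxy}-3-oxoprop-1-en-1-yl]-3-(2,2-dimethyl-1,3-benzodioxol-5-yl)-7,8-dioxobicyclo[2.2.2]oct-5-ene-2-carboxylate | O=C(/C=C/C1=C[C@H]2C(=O)C(=O)[C@@H]1[C@H](C(=O)OC(C)(C)C)[C@H]2c1ccc2OC(C)(C)Oc2c1)O[C@H](Cc1ccc2OC(C)(C)Oc2c1)C(=O)OC(C)(C)C | intermediate
29 | yunnaneic acid C | O=C(/C=C/C1=C[C@H]2C(=O)C(=O)[C@@H]1[C@H](C(=O)O)[C@H]2c1ccc(O)c(O)c1)O[C@H](Cc1ccc(O)c(O)c1)C(=O)O | target

## Step count and least certain steps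

Total step count: 20. Longest linear sequence: 16 steps (steps 1–13 and 18–20, from 3,4-dihydroxybenzaldehyde); the danshensu branch (steps 14–17) has 4 steps.

Step 11 (key step). Several things can go wrong.
- Closure at C7 instead of C4 (five-membered ring, bicyclo[3.2.1] skeleton) could compete. The acceptor is activated at both ends, and small-ring closure is normally the faster mode.
- Hydrogen transfer to the vinyl radical before ring closure could win, because the conformer with the arm axial is the minor one.
- A 1,5-hydrogen shift from a silicon methyl group to the vinyl radical would divert the chain.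
- The C7 radical could rearrange back through the cyclopropylcarbinyl radical if it is trapped too slowly.
- Under t-BuOK, equilibration could be incomplete or aldol self-condensation could intervene.

The fallback leaves radicals altogether. Keto-enoate 17 is reduced at the C4=C7 bond with [(Ph3P)CuH]6 to the saturated keto ester F1 (the vinyl iodide is retained). F1 is then closed by a zerovalent-palladium-catalysed intramolecular α-alkenylation of the ketone enolate (Pd(PPh3)4, t-BuOK, THF, reflux). Only the C4 enolate can reach the alkenylpalladium, so the C4–C5 bond and the bicyclo[2.2.2]octene form without any regiochemical choice at the alkene. The same base equilibrates C7, and the sequence arrives at 19.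

Step 5. The diene 6 carries an ester that lowers its reactivity and may isomerise about the arylidene bond under the acidic amine salt. The endo/exo or facial selectivity may be insufficient, and the amine can epimerise the formyl-bearing carbon of 8 through its enamine. The fallback uses a covalently bound auxiliary instead of a catalyst. Diene 6 is combined with (4R)-4-benzyl-3-(prop-2-enoyl)-1,3-oxazolidin-2-one and Et2AlCl at −78 °C; the chelated s-cis imide is attacked on the face away from the benzyl group, endo, to give imide F2. LiBH4 removes the auxiliary and gives the primary alcohol F3, and periodinane oxidation returns to aldehyde 8.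

Step 9. Selenenylation may occur at C3 instead of the hindered C7, the amide base may eliminate hydrogen iodide from the side arm, and syn-elimination of the selenoxide may compete with the [2,3]-shift. The fallback avoids selenium. The dienolate of 11 is protonated kinetically at C7 (LiN(i-Pr)2, then AcOH at −78 °C) to the β,γ-unsaturated ester F4. Its C3=C4 bond, the most electron-rich alkene, is epoxidised with 3-chloroperbenzoic acid to epoxide F5. DBU then opens the epoxide by elimination from the ester α-carbon, which arrives at the γ-hydroxy enoate 16.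

Step 19. Enolisation of the bicyclic ketone may be slow. The forcing conditions then needed could cost the acetonides through the acidity of selenous acid or oxidise the benzylic methylene of the lactate unit. The fallback oxidises the enolate carbon stepwise. Ketone 27 is converted with LiN(SiMe3)2 and Me3SiCl (THF, −78 °C) into the silyl enol ether F6, which can only form towards C2. Rubottom oxidation with dimethyldioxirane and mild aqueous work-up gives the α-hydroxy ketone F7, and periodinane oxidation arrives at diketone 28.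

## Further compounds

F1 | step 11 | tert-butyl (2S,3S)-3-[(1Z)-3-{[tert-butyl(dimethyl)silyl]oxy}-2-iodoprop-1-en-1-yl]-2-(2,2-dimethyl-1,3-benzodioxol-5-yl)-5-oxocyclohexane-1-carboxylate (C4=C7 of 17 saturated; mixture at the ester carbon) | CC(C)(C)[Si](C)(C)OC/C(I)=C/[C@H]1CC(=O)CC(C(=O)OC(C)(C)C)[C@H]1c1ccc2OC(C)(C)Oc2c1
F2 | step 5 | tert-butyl (5S,6R)-5-{[(4R)-4-benzyl-2-oxo-1,3-oxazolidin-3-yl]carbonyl}-6-(2,2-dimethyl-1,3-benzodioxol-5-yl)cyclohex-1-ene-1-carboxylate | O=C([C@H]1CCC=C(C(=O)OC(C)(C)C)[C@H]1c1ccc2OC(C)(C)Oc2c1)N1[C@H](Cc2ccccc2)COC1=O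
F3 | step 5 | tert-butyl 6-(2,2-dimethyl-1,3-benzodioxol-5-yl)-5-(hydroxymethyl)cyclohex-1-ene-1-carboxylate (cis, same configuration as 8) | OC[C@H]1CCC=C(C(=O)OC(C)(C)C)[C@H]1c1ccc2OC(C)(C)Oc2c1
F4 | step 9 | tert-butyl (5S,6S)-5-[(1Z)-3-{[tert-butyl(dimethyl)silyl]oxy}-2-iodoprop-1-en-1-yl]-6-(2,2-dimethyl-1,3-benzodioxol-5-yl)cyclohex-2-ene-1-carboxylate (mixture at C1) | CC(C)(C)[Si](C)(C)OC/C(I)=C/[C@H]1CC=CC(C(=O)OC(C)(C)C)[C@H]1c1ccc2OC(C)(C)Oc2c1
F5 | step 9 | 2,3-epoxide of F4 (tert-butyl 4-(iodoalkenyl)-3-aryl-7-oxabicyclo[4.1.0]heptane-2-carboxylate, mixture of epoxide and ester epimers) | CC(C)(C)[Si](C)(C)OC/C(I)=C/[C@H]1CC2OC2C(C(=O)OC(C)(C)C)[C@H]1c1ccc2OC(C)(C)Oc2c1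
F6 | step 19 | trimethylsilyl enol ether of 27 (C2=C3, OSiMe3 on C3) | O=C(/C=C/C1=C[C@H]2C=C(O[Si](C)(C)C)[C@@H]1[C@H](C(=O)OC(C)(C)C)[C@H]2c1ccc2OC(C)(C)Oc2c1)O[C@H](Cc1ccc2OC(C)(C)Oc2c1)C(=O)OC(C)(C)C
F7 | step 19 | C2-hydroxy derivative of 27 (α-hydroxy ketone, mixture at C2) | O=C(/C=C/C1=C[C@H]2C(O)C(=O)[C@@H]1[C@H](C(=O)OC(C)(C)C)[C@H]2c1ccc2OC(C)(C)Oc2c1)O[C@H](Cc1ccc2OC(C)(C)Oc2c1)C(=O)OC(C)(C)C
A1 | alternative 1 | ethenyl trans-6-(2,2-dimethyl-1,3-benzodioxol-5-yl)-3-formylcyclohexa-2,4-diene-1-carboxylate | C=COC(=O)[C@H]1C=C(C=O)C=C[C@@H]1c1ccc2OC(C)(C)Oc2c1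
A2 | alternative 1 | tricyclic lactone aldehyde (C7 carboxyl lactonised onto C3, C2 methylene, formyl on C5, aryl on C8) | O=CC1=C[C@H]2C[C@H](OC3=O)[C@@H]1[C@H]3[C@H]2c1ccc2OC(C)(C)Oc2c1
A3 | alternative 2 | cis-fused 4-(2,2-dimethyl-1,3-benzodioxol-5-yl)-6,6-dimethoxy-3,4,4a,5,6,8a-hexahydro-2H-chromen-2-one | O=C1C[C@@H](c2ccc3OC(C)(C)Oc3c2)[C@H]2CC(OC)(OC)C=C[C@H]2O1
A4 | alternative 2 | 3-(2,2-dimethyl-1,3-benzodioxol-5-yl)-5,5-dimethoxybicyclo[2.2.2]oct-7-ene-2-carboxylic acid (C2=C3 olefin, C5 ketal in the skeleton numbering) | COC1(OC)C[C@H]2C=C[C@@H]1[C@H](C(=O)O)[C@H]2c1ccc2OC(C)(C)Oc2c1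
A5 | alternative 3 | tert-butyl 2-(2,2-dimethyl-1,3-benzodioxol-5-yl)-3-ethenyl-6-ethynyl-4,4-dimethoxycyclohexane-1-carboxylate (vinyl and ethynyl cis-1,4) | C=C[C@H]1C(OC)(OC)C[C@@H](C#C)[C@H](C(=O)OC(C)(C)C)[C@H]1c1ccc2OC(C)(C)Oc2c1
A6 | alternative 3 | tert-butyl 3-(2,2-dimethyl-1,3-benzodioxol-5-yl)-6-ethenyl-8,8-dimethoxybicyclo[2.2.2]oct-5-ene-2-carboxylate | C=CC1=C[C@H]2C(OC)(OC)C[C@@H]1[C@H](C(=O)OC(C)(C)C)[C@H]2c1ccc2OC(C)(C)Oc2c1
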